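**Plan**

1. Numbering: C1 carries the acyloxy group, C4 the carboxyl C15, C5 the methyl C14, C7 the acrolein C11–C13, C8 the ketone, C9=C10 the enone alkene; β is the face of C14; the side-chain acid is C1'–C8'.
2. Enabling feature: ring B (C5, C6, C7, C8, C9, C10) is a cyclohexene whose C9=C10 alkene lies between the quaternary C5 and the oxygenated C8, the retron of a [4+2] adduct of a diene C8(O)=C9–C10=C5 with a vinyl ketone (C6=C7). Ring A (C1–C4, C5 with C14, C10, C15) is Hagemann's ester atom for atom.
3. Cuts: C5–C6 and C7–C8 (Diels–Alder), C11–C13 (Stille hydroxymethylation), the C1–O acyl bond (esterification), C9–C10 (Suzuki), C2'=C3' (Wittig) and the Robinson bonds of ring A.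
4. Forward: ring A by Robinson annulation, C10 iodination, asymmetric reduction, Suzuki coupling, side-chain ester, silyl dienol ether, ring B by cycloaddition with methyl vinyl ketone, then C13, the C8 ketone and the free acid.
5. Stereochemistry: C1 from reagent-controlled CBS reduction, C4 by keeping the cis diastereomer of that reduction, C5 from dienophile attack anti to the β groups at C1 and C4, C7 from the endo transition state (also the equatorial, thermodynamic position), C4' from an Evans methylation.

Key step: step 13

Remark: racemic 5 is taken to be configurationally stable at C4 under the non-basic conditions of step 3, so that step is planned as a divergent reduction of the racemate, not as a dynamic resolution.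

**Route**

Step 1
Reactants: 1 tert-butyl acetoacetate; 2 methyl vinyl ketone
Product: 4 racemic tert-butyl 2-methyl-4-oxocyclohex-2-ene-1-carboxylate (tert-butyl Hagemann ester), via Michael adduct 3 (not isolated)
Conditions: KOtBu (5 mol %), t-BuOH, 0 °C to rt; then pyrrolidine (20 mol %), AcOH (20 mol %), 60 °C
Reagents that add atoms: none
Why: Michael addition followed by intramolecular aldol condensation of the methyl ketone onto the acetoacetate carbonyl (Robinson annulation) is the classical entry to Hagemann esters and should give ring A with C14, C15 and the C1 oxygen in place, C4 being racemic at this stage.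

Step 2
Reactants: 4 racemic tert-butyl Hagemann ester
Product: 5 racemic tert-butyl 3-iodo-2-methyl-4-oxocyclohex-2-ene-1-carboxylate
Conditions: I2, pyridine, CH2Cl2, rt
Reagents that add atoms: iodine, II
Why: Pyridine-mediated α-iodination of cyclic enones (addition, iodination, elimination) is routine for 3-methylcyclohexenones and should place the halide on C10.

Step 3
Reactants: 5 racemic iodoenone
Product: 6 tert-butyl (1S,4R)-4-hydroxy-3-iodo-2-methylcyclohex-2-ene-1-carboxylate (cis)
Conditions: (S)-Me-CBS [(3aS)-1-methyl-3,3-diphenyltetrahydro-1H,3H-pyrrolo[1,2-c][1,3,2]oxazaborole] (20 mol %), BH3·SMe2, THF, −20 °C; MeOH; chromatography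
Reagents that add atoms: none
Why: Corey–Bakshi–Shibata reduction of 2-iodocyclohexenones is reagent-controlled (the iodoalkene arm acts as the large group), so both enantiomers of 5 should give the R carbinol at C1 (plan numbering); the enantiomer with S configuration at C4 gives cis alcohol 6, and the other gives the separable trans diastereomer, which can be reoxidised and recycled.

Step 4
Reactants: 6 cis iodo alcohol; 7 (E)-2-ethoxyvinylboronic acid pinacol ester
Product: 8 tert-butyl (1S,4R)-3-[(E)-2-ethoxyethenyl]-4-hydroxy-2-methylcyclohex-2-ene-1-carboxylate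
Conditions: PdCl2(dppf) (5 mol %), K3PO4, THF/H2O, 60 °C
Reagents that add atoms: none
Why: Suzuki–Miyaura coupling of a vinyl iodide with an alkenylboronate proceeds with retention at both partners and tolerates the free hydroxyl, so it should form C9–C10 and bring in C8 at the aldehyde oxidation level as an E enol ether.

Step 5
Reactants: 9 (S)-4-benzyl-2-oxazolidinone; 10 hexanoyl chloride
Product: 11 (S)-4-benzyl-3-hexanoyl-2-oxazolidinone
Conditions: Et3N, DMAP (10 mol %), CH2Cl2, 0 °C to rt
Reagents that add atoms: none
Why: DMAP-catalysed N-acylation with an acid chloride is a standard way to load the Evans auxiliary.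

Step 6
Reactants: 11 N-hexanoyl oxazolidinone
Product: 13 (S)-4-benzyl-3-[(S)-2-methylhexanoyl]-2-oxazolidinone, via sodium Z-enolate 12 (not isolated)
Conditions: NaN(SiMe3)2, THF, −78 °C; MeI, −78 °C
Reagents that add atoms: iodomethane, CI
Why: Evans alkylation, in which the chelated Z-enolate is methylated on the face away from the benzyl group, should set the S configuration of the future C4'.

Step 7
Reactants: 13 methylated imide
Product: 14 (S)-2-methylhexan-1-ol
Conditions: LiBH4, H2O (1 equiv), Et2O, 0 °C
Reagents that add atoms: none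
Why: Reductive cleavage of N-acyl oxazolidinones with LiBH4 gives the primary alcohol without epimerisation and returns the auxiliary.

Step 8
Reactants: 14 (S)-2-methylhexan-1-ol; 15 ethyl 2-(triphenylphosphoranylidene)propanoate
Product: 17 ethyl (2E,4S)-2,4-dimethyloct-2-enoate, via (S)-2-methylhexanal 16 (not isolated)
Conditions: PhI(OAc)2, TEMPO (10 mol %), CH2Cl2, rt; then 15, rt
Reagents that add atoms: none
Why: Nitroxyl-catalysed oxidation followed in the same flask by Wittig olefination with a stabilised α-methyl ylide avoids isolating the volatile, epimerisable aldehyde and should give the E trisubstituted enoate.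

Step 9
Reactants: 17 ethyl enoate
Product: 18 (2E,4S)-2,4-dimethyloct-2-enoic acid
Conditions: LiOH, THF/MeOH/H2O, 40 °C; then 1 M HCl
Reagents that add atoms: lithium hydroxide, [Li+].[OH-]
Why: Saponification is safe here because the γ stereocentre of the enoate is not acidic under aqueous hydroxide.

Step 10
Reactants: 18 side-chain acid; 8 dienol ether alcohol
Product: 20 tert-butyl (1S,4R)-4-[(2E,4S)-2,4-dimethyloct-2-enoyloxy]-3-[(E)-2-ethoxyethenyl]-2-methylcyclohex-2-ene-1-carboxylate, via mixed anhydride 19 (not isolated)
Conditions: 2,4,6-trichlorobenzoyl chloride, Et3N, toluene, rt; then 8, DMAP, rt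
Reagents that add atoms: none
Why: Yamaguchi esterification couples hindered α,β-unsaturated acids to secondary allylic alcohols with retention at C1 and under basic conditions that spare the enol ether.

Step 11
Reactants: 20 ethyl dienol ether ester
Product: 21 tert-butyl (1S,4R)-4-[(2E,4S)-2,4-dimethyloct-2-enoyloxy]-2-methyl-3-(2-oxoethyl)cyclohex-2-ene-1-carboxylate
Conditions: oxalic acid, THF/H2O, 0 °C to rt
Reagents that add atoms: water, O
Why: Mild acid hydrolysis of a dienol ether (kinetic protonation at C9, as in the unmasking of Birch-type dienol ethers) should give the β,γ-unsaturated aldehyde without moving the C5=C10 alkene or touching the tert-butyl ester.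

Step 12
Reactants: 21 β,γ-unsaturated aldehyde
Product: 22 tert-butyl (1S,4R)-3-[(E)-2-(tert-butyldimethylsilyloxy)ethenyl]-4-[(2E,4S)-2,4-dimethyloct-2-enoyloxy]-2-methylcyclohex-2-ene-1-carboxylate
Conditions: TBSOTf (1.2 equiv), Et3N, CH2Cl2, −78 °C to 0 °C
Reagents that add atoms: tert-butyldimethylsilyl triflate, CC(C)(C)[Si](C)(C)OS(=O)(=O)C(F)(F)F
Why: Soft enolisation (O-silylation, then deprotonation at C9, the only α position) should give the conjugated silyl dienol ether, with the E isomer expected because a Z silyloxy group would clash with ring A (allylic strain), and the low temperature keeps the tert-butyl ester intact.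

Step 13
Reactants: 22 silyl dienol ether; 2 methyl vinyl ketone
Product: 23 tert-butyl 7α-acetyl-8α-(tert-butyldimethylsilyloxy)-1β-[(2E,4S)-2,4-dimethyloct-2-enoyloxy]-5β-methyl-Δ9(10)-octalin-4β-carboxylate (plan numbering)
Conditions: 2 (5 equiv), BHT (1 mol %), CH2Cl2, 1.2 GPa, 25 °C
Reagents that add atoms: none
Why: This is a normal-electron-demand Diels–Alder reaction in which the 1-silyloxy group raises the diene HOMO and puts its largest coefficient on C5, so C5 bonds to the enone β-carbon (C6) and C8 to the α-carbon (C7) in one suprafacial, asynchronous event; the closest precedents are cycloadditions of 1-silyloxybutadienes with enones and of 2-methyl-1-vinylcyclohexenes that create an angular methyl group. Ring B closes as a six-membered carbocycle by [4+2] cycloaddition, both bonds forming in the same step and the C9=C10 alkene remaining. C5 is controlled by ring A, since the C1 acyloxy and C4 ester groups both lie on the β face, the dienophile adds to the α face and C14 ends up β. C7 follows from the endo orientation of the acetyl group (7α, also the equatorial position), and C8 from the E geometry of the diene (8α, erased later by oxidation). The step needs ortho regioselectivity, which the silyloxy group secures, and α-face selectivity, which the two β substituents secure. Because C14 is the inside substituent at the C5 terminus the s-cis conformer is strained, so pressure rather than heat is used to speed the cycloaddition without opening a [1,5]-hydrogen shift.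

Step 14
Reactants: 23 Diels–Alder adduct
Product: 25 enol triflate (23 with 1-(trifluoromethanesulfonyloxy)ethenyl at C7 in place of acetyl), via potassium enolate 24 (not isolated)
Conditions: KN(SiMe3)2 (1.05 equiv), THF, −78 °C; PhNTf2, −78 °C to 0 °C
Reagents that add atoms: N-phenylbis(trifluoromethanesulfonimide), O=S(=O)(N(c1ccccc1)S(=O)(=O)C(F)(F)F)C(F)(F)F
Why: Kinetic deprotonation of a methyl ketone occurs at the methyl group and not at the hindered C7 methine (so C7 is untouched and no β-elimination of the silyloxy group can start), and O-triflation of the enolate is standard.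

Step 15
Reactants: 25 enol triflate
Product: 26 allylic alcohol (23 with 3-hydroxyprop-1-en-2-yl at C7: C11=C12 and C13–OH)
Conditions: Bu3SnCH2OH (1.5 equiv), Pd(PPh3)4 (10 mol %), LiCl, 1,4-dioxane, 90 °C
Reagents that add atoms: (tributylstannyl)methanol, CCCC[Sn](CCCC)(CCCC)CO
Why: Stille coupling of enol triflates with (tributylstannyl)methanol is an established hydroxymethylation, and it brings in C13 as an alcohol while C8 is still protected, so no γ-hydroxy aldehyde and hence no lactol can arise.

Step 16
Reactants: 26 allylic alcohol silyl ether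
Product: 27 diol (8α-OH and 13-OH)
Conditions: HF·pyridine, pyridine, THF, 0 °C to rt
Reagents that add atoms: none
Why: Buffered HF·pyridine cleaves a secondary TBS ether without affecting the esters or ionising the allylic positions.

Step 17
Reactants: 27 diol
Product: 28 integric acid tert-butyl ester
Conditions: (COCl)2, DMSO, CH2Cl2, −78 °C; Et3N, −78 °C to −30 °C
Reagents that add atoms: none
Why: Swern oxidation turns both hydroxyls into alkoxysulfonium salts before base is added, so the 1,4-diol should go to the keto aldehyde without lactol or lactone formation, and the low temperature should keep the equatorial C7 centre and the unconjugated acrolein in place.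

Step 18
Reactants: 28 integric acid tert-butyl ester
Product: 29 integric acid
Conditions: CF3CO2H/CH2Cl2 (1:4), 0 °C
Reagents that add atoms: none
Why: Acidolysis of the tert-butyl ester (loss of 2-methylpropene) frees the C15 acid under conditions to which the secondary enoate ester, the enone and the enal should be inert.

**Compound list**

1 | tert-butyl acetoacetate | CC(=O)CC(=O)OC(C)(C)C | starting material
2 | methyl vinyl ketone | C=CC(C)=O | starting material
3 | tert-butyl 2-acetyl-5-oxohexanoate (Michael adduct) | CC(=O)CCC(C(C)=O)C(=O)OC(C)(C)C | intermediate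
4 | racemic tert-butyl 2-methyl-4-oxocyclohex-2-ene-1-carboxylate | CC1=CC(=O)CCC1C(=O)OC(C)(C)C | intermediate
5 | racemic tert-butyl 3-iodo-2-methyl-4-oxocyclohex-2-ene-1-carboxylate | CC1=C(I)C(=O)CCC1C(=O)OC(C)(C)C | intermediate
6 | tert-butyl (1S,4R)-4-hydroxy-3-iodo-2-methylcyclohex-2-ene-1-carboxylate | CC1=C(I)[C@H](O)CC[C@@H]1C(=O)OC(C)(C)C | intermediate
7 | (E)-2-ethoxyvinylboronic acid pinacol ester | CCO/C=C/B1OC(C)(C)C(C)(C)O1 | starting material
8 | tert-butyl (1S,4R)-3-[(E)-2-ethoxyethenyl]-4-hydroxy-2-methylcyclohex-2-ene-1-carboxylate | CC1=C(/C=C/OCC)[C@H](O)CC[C@@H]1C(=O)OC(C)(C)C | intermediate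
9 | (S)-4-benzyl-2-oxazolidinone | O=C1N[C@@H](Cc2ccccc2)CO1 | starting material
10 | hexanoyl chloride | CCCCCC(=O)Cl | starting material
11 | (S)-4-benzyl-3-hexanoyl-2-oxazolidinone | CCCCCC(=O)N1C(=O)OC[C@@H]1Cc1ccccc1 | intermediate
12 | sodium Z-enolate of 11 | CCCC/C=C(\[O-])N1C(=O)OC[C@@H]1Cc1ccccc1.[Na+] | intermediate
13 | (S)-4-benzyl-3-[(S)-2-methylhexanoyl]-2-oxazolidinone | CCCC[C@H](C)C(=O)N1C(=O)OC[C@@H]1Cc1ccccc1 | intermediate
14 | (S)-2-methylhexan-1-ol | CCCC[C@H](C)CO | intermediate
15 | ethyl 2-(triphenylphosphoranylidene)propanoate | CCOC(=O)C(C)=P(c1ccccc1)(c1ccccc1)c1ccccc1 | starting material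
16 | (S)-2-methylhexanal | CCCC[C@H](C)C=O | intermediate
17 | ethyl (2E,4S)-2,4-dimethyloct-2-enoate | CCCC[C@H](C)/C=C(\C)C(=O)OCC | intermediate
18 | (2E,4S)-2,4-dimethyloct-2-enoic acid | CCCC[C@H](C)/C=C(\C)C(=O)O | intermediate
19 | mixed anhydride of 18 with 2,4,6-trichlorobenzoic acid | CCCC[C@H](C)/C=C(\C)C(=O)OC(=O)c1c(Cl)cc(Cl)cc1Cl | intermediate
20 | ethyl dienol ether ester (ring A, 1β-acyloxy, 4β-CO2tBu) | CC1=C(/C=C/OCC)[C@H](OC(=O)/C(C)=C/[C@@H](C)CCCC)CC[C@@H]1C(=O)OC(C)(C)C | intermediate
21 | β,γ-unsaturated aldehyde (C8 aldehyde on ring A) | CC1=C(CC=O)[C@H](OC(=O)/C(C)=C/[C@@H](C)CCCC)CC[C@@H]1C(=O)OC(C)(C)C | intermediate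
22 | ring A (E)-silyl dienol ether | CC1=C(/C=C/O[Si](C)(C)C(C)(C)C)[C@H](OC(=O)/C(C)=C/[C@@H](C)CCCC)CC[C@@H]1C(=O)OC(C)(C)C | intermediate
23 | 7α-acetyl-8α-silyloxy octalin (Diels–Alder adduct) | CC(=O)[C@@H]1C[C@@]2(C)C(=C[C@@H]1O[Si](C)(C)C(C)(C)C)[C@H](OC(=O)/C(C)=C/[C@@H](C)CCCC)CC[C@@H]2C(=O)OC(C)(C)C | intermediate
24 | potassium enolate of 23 (methyl side) | C=C([O-])[C@@H]1C[C@@]2(C)C(=C[C@@H]1O[Si](C)(C)C(C)(C)C)[C@H](OC(=O)/C(C)=C/[C@@H](C)CCCC)CC[C@@H]2C(=O)OC(C)(C)C.[K+] | intermediate
25 | enol triflate at C11 | C=C(OS(=O)(=O)C(F)(F)F)[C@@H]1C[C@@]2(C)C(=C[C@@H]1O[Si](C)(C)C(C)(C)C)[C@H](OC(=O)/C(C)=C/[C@@H](C)CCCC)CC[C@@H]2C(=O)OC(C)(C)C | intermediate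
26 | 13-hydroxy 8α-silyl ether | C=C(CO)[C@@H]1C[C@@]2(C)C(=C[C@@H]1O[Si](C)(C)C(C)(C)C)[C@H](OC(=O)/C(C)=C/[C@@H](C)CCCC)CC[C@@H]2C(=O)OC(C)(C)C | intermediate
27 | 8α,13-diol | C=C(CO)[C@@H]1C[C@@]2(C)C(=C[C@@H]1O)[C@H](OC(=O)/C(C)=C/[C@@H](C)CCCC)CC[C@@H]2C(=O)OC(C)(C)C | intermediate
28 | integric acid tert-butyl ester | C=C(C=O)[C@@H]1C[C@@]2(C)C(=CC1=O)[C@H](OC(=O)/C(C)=C/[C@@H](C)CCCC)CC[C@@H]2C(=O)OC(C)(C)C | intermediate
29 | integric acid (1R,4S,5R,7S; side chain 2E,4S) | C=C(C=O)[C@@H]1C[C@@]2(C)C(=CC1=O)[C@H](OC(=O)/C(C)=C/[C@@H](C)CCCC)CC[C@@H]2C(=O)O | target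

**Step count and risks**

Total: 18 steps. Longest linear sequence: 14 steps (steps 5 to 18, from the oxazolidinone and hexanoyl chloride); 13 steps from tert-butyl acetoacetate.

Step 13. The s-cis conformer of the diene is strained by the inside methyl C14, so cycloaddition may be outrun by polymerisation of the enone, loss of the enol ether or a [1,5]-hydrogen shift, and facial selectivity may erode if forcing conditions are needed. The fallback sets out from 22 and uses but-3-yn-2-one as a linear, more reactive 2π partner (toluene, 60 °C), which forms the same two bonds and should give the cyclohexa-1,4-diene adduct F1. Conjugate reduction of its C6=C7 enone with [(Ph3P)CuH]6 (benzene/H2O, rt), which should leave the hindered side-chain enoate alone, and protonation to the equatorial acetyl compound returns to the route at 23.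

Step 12. Enolisation may deliver the Z silyl enol ether, or the aldehyde may slip into conjugation before silylation; either gives a diene that cannot reach the reactive geometry. The fallback sets out from 20, whose E geometry is fixed by the coupling, and uses it directly as the diene with 2 under the conditions of step 13 to give the 8α-ethoxy adduct F2. This is taken through the chemistry of steps 14 and 15: the potassium enolate F3, the ethoxy enol triflate F4 and the ethoxy allylic alcohol F5. The primary allylic alcohol is then oxidised with MnO2 to the ethoxy enal F6. Finally the C8 ketone is unveiled with DDQ in wet CH2Cl2 (hydride abstraction at the allylic ether carbon, then hydrolysis of the oxocarbenium ion), which returns to the route at 28.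

Step 15. Slow transmetalation of the sp3 stannane may let the enol triflate decay by protodetriflation, or let zerovalent palladium ionise the allylic ester at C1. The fallback sets out from 23 and methylenates the acetyl group under Takai–Lombardo conditions (Zn, CH2Br2, TiCl4, THF) to the isopropenyl compound F7. Allylic hydroxylation of its methyl group with SeO2 (catalytic) and t-BuOOH (ene reaction, then [2,3]-shift) returns to the route at 26.

**Further compounds**

F1 | step 13 | cyclohexa-1,4-diene adduct (7-acetyl, C6=C7, 8α-silyloxy) | CC(=O)C1=C[C@@]2(C)C(=C[C@@H]1O[Si](C)(C)C(C)(C)C)[C@H](OC(=O)/C(C)=C/[C@@H](C)CCCC)CC[C@@H]2C(=O)OC(C)(C)C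
F2 | step 12 | 8α-ethoxy adduct (7α-acetyl) | CC(=O)[C@@H]1C[C@@]2(C)C(=C[C@@H]1OCC)[C@H](OC(=O)/C(C)=C/[C@@H](C)CCCC)CC[C@@H]2C(=O)OC(C)(C)C
F3 | step 12 | potassium enolate of F2 | C=C([O-])[C@@H]1C[C@@]2(C)C(=C[C@@H]1OCC)[C@H](OC(=O)/C(C)=C/[C@@H](C)CCCC)CC[C@@H]2C(=O)OC(C)(C)C.[K+]
F4 | step 12 | ethoxy enol triflate | C=C(OS(=O)(=O)C(F)(F)F)[C@@H]1C[C@@]2(C)C(=C[C@@H]1OCC)[C@H](OC(=O)/C(C)=C/[C@@H](C)CCCC)CC[C@@H]2C(=O)OC(C)(C)C
F5 | step 12 | ethoxy allylic alcohol (13-OH) | C=C(CO)[C@@H]1C[C@@]2(C)C(=C[C@@H]1OCC)[C@H](OC(=O)/C(C)=C/[C@@H](C)CCCC)CC[C@@H]2C(=O)OC(C)(C)C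
F6 | step 12 | ethoxy enal | C=C(C=O)[C@@H]1C[C@@]2(C)C(=C[C@@H]1OCC)[C@H](OC(=O)/C(C)=C/[C@@H](C)CCCC)CC[C@@H]2C(=O)OC(C)(C)C
F7 | step 15 | isopropenyl compound (8α-silyloxy) | C=C(C)[C@@H]1C[C@@]2(C)C(=C[C@@H]1O[Si](C)(C)C(C)(C)C)[C@H](OC(=O)/C(C)=C/[C@@H](C)CCCC)CC[C@@H]2C(=O)OC(C)(C)C
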